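**Strategy.** Everything rests on cutting the dihydrofuran at its O–C(benzylic) bond together with the C3–OH bond, which leads back to an achiral (E)-3-(4-methoxybenzylidene)spirochromanone. The key step exploits that the C3 hydroxyl and the furan O–CH(anisyl) bond are anti on adjacent carbons (an opened enone epoxide) and that spiro carbon C2 carries two identical arms of the cyclohexanetrione ring. One catalyst-controlled epoxidation, followed by opening by the arm oxygen, sets C3, the benzylic carbon and the spiro carbon and closes the furan. The precursor keeps both acidic enol oxygens as methyl ethers, so it is neutral and symmetric by construction. The pyran is added last through a reagent-controlled ketone reduction.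

Key step: step 4

Remark (assumption): C2 (spiro), C3 and C4 are chromanone locants and primed locants belong to the six-membered carbocycle; 1,3-dione units are drawn in one tautomeric form; the facial preference of the cinchonidinium catalyst is assumed to follow that known for chalcone.

Step 1
Reactants: 1 1-fluoro-3,5-dimethoxybenzene
Product: 2 1-(2-fluoro-4,6-dimethoxyphenyl)ethan-1-one
Conditions: AcCl, AlCl3, CH2Cl2, −10 to 0 °C
Reagents that add atoms: acetyl chloride, CC(=O)Cl
Why: Friedel–Crafts acylation should go to C2 of 1, which is para to one methoxy group, ortho to the other and flanked by the small fluorine (the counterpart of the C4-selective acylation of 1,3-dimethoxybenzene), whereas the position between the two methoxy groups is more hindered.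

Step 2
Reactants: 2 1-(2-fluoro-4,6-dimethoxyphenyl)ethan-1-one; 3 2,6-dimethoxy-1,4-benzoquinone
Product: 5 2',5,6',7-tetramethoxyspiro[chromane-2,1'-cyclohexa-2',5'-diene]-4,4'-dione, via lithium aldolate 4 (not isolated)
Conditions: LiN(SiMe3)2, THF, −78 °C; 3, −78 °C; then DMPU, −78 to 25 °C; AcOH quench
Reagents that add atoms: none
Why: Kinetic aldol-type 1,2-addition of the lithium enolate should take the quinone carbonyl between the two methoxy-bearing carbons (the other carbonyl is a doubly vinylogous ester), and the tertiary alkoxide then displaces the fluoride ortho to the aryl ketone in an intramolecular SNAr closure of the six-membered ring, the irreversible loss of fluoride draining any reversible fragmentation of the aldolate.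

Step 3
Reactants: 5 2',5,6',7-tetramethoxyspiro[chromane-2,1'-cyclohexa-2',5'-diene]-4,4'-dione; 6 4-methoxybenzaldehyde
Product: 7 (E)-2',5,6',7-tetramethoxy-3-(4-methoxybenzylidene)spiro[chromane-2,1'-cyclohexa-2',5'-diene]-4,4'-dione
Conditions: 6, HCl (1.25 M in MeOH), 25 to 40 °C
Reagents that add atoms: none
Why: Acid-catalysed crossed aldol condensation (Claisen–Schmidt type) at C3, the only enolisable carbon, should give the thermodynamically preferred (E)-benzylidene ketone (anisyl anti to the C4 carbonyl, syn to the spiro carbon); acid is chosen because base would open the chromanone by β-elimination of the phenoxide, and methanol makes any exchange of the two enol ethers degenerate.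

Step 4
Reactants: 7 (E)-2',5,6',7-tetramethoxy-3-(4-methoxybenzylidene)spiro[chromane-2,1'-cyclohexa-2',5'-diene]-4,4'-dione
Product: 9 (spiro C2 S; C3 R; benzylic S)-3-hydroxy spiro tetracycle with cis-fused dihydrofuran and free 1,3-dione (drawn as diketone), via spiro-epoxide 8 (not isolated)
Conditions: N-(9-anthracenylmethyl)-O-benzyldihydrocinchonidinium bromide (10 mol %), aq. NaOCl, toluene, 0 to 25 °C; aq. Na2SO3; then 1 M HCl, THF, 0 to 25 °C
Reagents that add atoms: sodium hypochlorite, [Na+].[O-]Cl; water, O
Why: Proposed new method: the chiral ammonium hypochlorite ion pair adds to the benzylic β-carbon of the chromanone enone and the enolate closes the oxirane (Weitz–Scheffer, 3-exo-tet), and because the chromanone plane is a mirror plane of 7 the two alkene faces are enantiotopic, so the catalyst's choice fixes C3 (closest known reactions: cinchona phase-transfer epoxidation of chalcones and 2-arylidene-1-tetralones, and the acid-triggered unmasking and ring closure of protected 2'-hydroxychalcone epoxides to dihydroflavonols). Dilute acid then ionises the p-anisyl epoxide towards the benzylic carbon and hydrolyses the vinylogous methyl esters, and the enol oxygen of the arm on the face opposite the C3–O bond captures the benzylic carbon with inversion, closing the dihydrofuran in a 5-endo epoxide opening (both oxirane carbons end up in the new ring, which is exo only with respect to the breaking C–O bond). C3 is set by the catalyst; the spiro carbon follows from C3 because only the arm trans to the C3 oxygen can reach the benzylic carbon, which makes the chromanone–furan fusion cis; the benzylic centre follows from the (E)-alkene plus inversion, and a fully ionised pathway should converge on the same isomer with the anisyl group on the convex face, cis to the C3 hydroxyl. The cinchonidinium salt is chosen by analogy with chalcone, for which it is taken to give the (αS,βR)-epoxide, the sense required here (C3 R, benzylic R in 8). The step needs enantioface selection, secured by a neutral, rigid s-cis enone with no acidic enol to pair with the catalyst; attack at the benzylidene enone and not the dienone, secured by the methoxy groups on both dienone β-carbons; and O- rather than C-capture of the benzylic carbon, favoured by the in-plane five-membered approach of the arm oxygen over bridging attack by C3'.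

Step 5
Reactants: 9 (spiro C2 S; C3 R; benzylic S)-3-hydroxy spiro tetracycle with free 1,3-dione; 10 3-chloro-1-(4-methoxyphenyl)propan-1-one
Product: 11 C5'-[3-(4-methoxyphenyl)-3-oxopropyl] derivative of 9 (drawn as the C6' enol)
Conditions: 10, Et3N, THF, 0 to 25 °C
Reagents that add atoms: none
Why: Michael addition of C5', the only carbon flanked by two carbonyl groups, to the aryl vinyl ketone released from 10 by loss of HCl should give the C-alkylated dione, as is usual for cyclic 1,3-diones, with one equivalent of acceptor limiting double addition and the three stereocentres untouched.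

Step 6
Reactants: 11 C5'-[3-(4-methoxyphenyl)-3-oxopropyl] derivative of 9
Product: 13 target CNP0251458.1 (spiro C2 S; C3 R; furan benzylic S; pyran C2 R), via (R)-carbinol 12 (not isolated)
Conditions: RuCl(p-cymene)[(R,R)-TsDPEN] (2 mol %), HCO2H/Et3N 5:2, EtOAc, 30 °C; then PPTS, 4 Å MS, CH2Cl2, 25 °C
Reagents that add atoms: none
Why: Noyori–Ikariya asymmetric transfer hydrogenation should reduce only the unhindered anisyl ketone (the C4 ketone is neopentylic, peri-methoxylated and a vinylogous carbonate), the (R,R)-ligand setting the (R)-carbinol by reagent control, and acid-catalysed hemiketalisation–dehydration then closes the pyran through the C6' carbonyl (the true ketone, whereas C4' is a vinylogous ester carbonyl, and the cross-conjugated dienone formed is the more stable enol ether) without breaking the carbinol C–O bond, so pyran C2 stays R.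

**Compound list**

1 | 1-fluoro-3,5-dimethoxybenzene | COc1cc(F)cc(OC)c1 | starting material
2 | 1-(2-fluoro-4,6-dimethoxyphenyl)ethan-1-one | CC(=O)c1c(F)cc(OC)cc1OC | intermediate
3 | 2,6-dimethoxy-1,4-benzoquinone | COC1=CC(=O)C=C(OC)C1=O | starting material
4 | lithium 1-[2-(2-fluoro-4,6-dimethoxyphenyl)-2-oxoethyl]-2,6-dimethoxy-4-oxocyclohexa-2,5-dien-1-olate (lithium aldolate, formed in the flask) | [Li+].[O-]C1(CC(=O)c2c(F)cc(OC)cc2OC)C(OC)=CC(=O)C=C1OC | intermediate
5 | 2',5,6',7-tetramethoxyspiro[chromane-2,1'-cyclohexa-2',5'-diene]-4,4'-dione (achiral) | COC1=CC(=O)C=C(OC)C12CC(=O)c1c(OC)cc(OC)cc1O2 | intermediate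
6 | 4-methoxybenzaldehyde | COc1ccc(C=O)cc1 | starting material
7 | (E)-2',5,6',7-tetramethoxy-3-(4-methoxybenzylidene)spiro[chromane-2,1'-cyclohexa-2',5'-diene]-4,4'-dione (achiral key precursor; anisyl syn to the spiro carbon) | COC1=CC(=O)C=C(OC)C12Oc1cc(OC)cc(OC)c1C(=O)/C2=C/c1ccc(OC)cc1 | intermediate
8 | spiro-epoxide of 7 across C3 and the benzylic carbon (C3 R, benzylic R; anisyl trans to the C4 carbonyl; formed in the flask) | COC1=CC(=O)C=C(OC)C13Oc4cc(OC)cc(OC)c4C(=O)[C@]35O[C@@H]5c3ccc(OC)cc3 | intermediate
9 | 3-hydroxy spiro tetracycle: chromanone cis-fused to a 2-(4-methoxyphenyl)dihydrofuran that is an enol ether of the cyclohexane-1,3-dione ring (spiro C2 S, C3 R, benzylic S; OH cis to anisyl; drawn as diketone) | O=C1CC(=O)[C@]23Oc4cc(OC)cc(OC)c4C(=O)[C@@]2(O)[C@H](c2ccc(OC)cc2)OC3=C1 | intermediate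
10 | 3-chloro-1-(4-methoxyphenyl)propan-1-one | COc1ccc(C(=O)CCCl)cc1 | starting material
11 | 9 carrying a 3-(4-methoxyphenyl)-3-oxopropyl group at C5' (core stereocentres as in 9; drawn as the C6' enol) | COc1ccc(C(=O)CCC3=C(O)[C@]24Oc5cc(OC)cc(OC)c5C(=O)[C@@]2(O)[C@H](c2ccc(OC)cc2)OC4=CC3=O)cc1 | intermediate
12 | (R)-3-hydroxy-3-(4-methoxyphenyl)propyl analogue of 11 (core as in 9; formed in the flask) | COc1ccc([C@H](O)CCC3=C(O)[C@]24Oc5cc(OC)cc(OC)c5C(=O)[C@@]2(O)[C@H](c2ccc(OC)cc2)OC4=CC3=O)cc1 | intermediate
13 | CNP0251458.1 (spiro C2 S, C3 R, furan benzylic S, pyran C2 R) | COc1ccc([C@H]2CCC3=C(O2)[C@]24Oc5cc(OC)cc(OC)c5C(=O)[C@@]2(O)[C@H](c2ccc(OC)cc2)OC4=CC3=O)cc1 | target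

**Step count.** Total: 6 steps. Longest linear sequence: 6 steps (1 to 13).

**Steps most likely to fail**

1. Step 4 (proposed new method). Enantioface discrimination may be weak on this hindered, electron-rich trisubstituted enone. In the acid stage the benzylic cation may also be diverted by a 1,2-acyl shift before the arm oxygen is unmasked. The fallback uses known chemistry, sets out from 7 and returns at 9. Both enol ethers of 7 are hydrolysed first (2 M HCl, dioxane, 60 °C) to the free trione (E)-3-(4-methoxybenzylidene)-5,7-dimethoxyspiro[chromane-2,1'-cyclohexane]-2',4,4',6'-tetrone F1. F1 is then epoxidised by the classical Weitz–Scheffer method (H2O2, NaOH, aqueous methanol, 0 °C). In this basic medium the trione enolate opens the racemic spiro-epoxy trione F2 without a free cation, and a brief adjustment to pH 4 completes the closure to the racemic hydroxy dihydrofuran dione F3. The enantiomers of the acidic dione are then separated by preparative chromatography on a chiral stationary phase, and the route continues with 9.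

2. Step 2. The lithium aldolate may fragment back to enolate and quinone, and conjugate addition or electron transfer between the two may then outrun displacement of the deactivated fluoride. Any excess base would also open 5 by β-elimination of the phenoxide. The fallback sets out from 3 and returns at 7. The lithium enolate of commercial 1-(2,4,6-trifluorophenyl)ethan-1-one is added to 3 at −78 °C to give the trifluoroaryl lithium aldolate F4. Its ortho fluoride, activated by two further fluorines, should be displaced on warming only to about −20 °C, giving 5,7-difluoro-2',6'-dimethoxyspiro[chromane-2,1'-cyclohexa-2',5'-diene]-4,4'-dione F5. Acid-catalysed condensation with 6 as in step 3 gives the (E)-5,7-difluoro benzylidene compound F6. Both aryl fluorides, ortho and para to the ketone, are then exchanged with NaOMe in MeOH (25 to 50 °C) to reach 7; exchange at the dienone enol ethers is degenerate.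

3. Step 3. Acid may open the chromanone of 5 by retro-oxa-Michael reaction to an acyl quinone methide, which would re-close to an aromatised benzofuranone. The hindered C3 enol may also fail to add to the aldehyde. The fallback sets out from 5 and returns at 7. Compound 5 is converted under aprotic soft enolisation (Me3SiOTf, Et3N, CH2Cl2, 0 °C) into its trimethylsilyl enol ether F7. F7 is added to commercial 4-methoxybenzaldehyde dimethyl acetal with catalytic Me3SiOTf at −78 °C (Mukaiyama aldol-type addition) to give the β-methoxy ketone F8. Methanol is then eliminated with catalytic TsOH in toluene at 60 °C (E1 through the p-anisyl cation) to give 7.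

**Further compounds**

F1 | step 4 | (E)-3-(4-methoxybenzylidene)-5,7-dimethoxyspiro[chromane-2,1'-cyclohexane]-2',4,4',6'-tetrone (free trione, enolised) | O=C1CC(=O)C2(Oc3cc(OC)cc(OC)c3C(=O)/C2=C/c2ccc(OC)cc2)C(=O)C1
F2 | step 4 | racemic spiro-epoxy trione (anisyl trans to the C4 carbonyl; one enantiomer drawn) | O=C1CC(=O)C2(Oc3cc(OC)cc(OC)c3C(=O)[C@]24O[C@@H]4c2ccc(OC)cc2)C(=O)C1
F3 | step 4 | racemic hydroxy dihydrofuran dione (relative configuration of 9; one enantiomer drawn) | O=C1CC(=O)[C@]23Oc4cc(OC)cc(OC)c4C(=O)[C@@]2(O)[C@H](c2ccc(OC)cc2)OC3=C1
F4 | step 2 | lithium 2,6-dimethoxy-4-oxo-1-[2-oxo-2-(2,4,6-trifluorophenyl)ethyl]cyclohexa-2,5-dien-1-olate | [Li+].[O-]C1(CC(=O)c2c(F)cc(F)cc2F)C(OC)=CC(=O)C=C1OC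
F5 | step 2 | 5,7-difluoro-2',6'-dimethoxyspiro[chromane-2,1'-cyclohexa-2',5'-diene]-4,4'-dione | COC1=CC(=O)C=C(OC)C12CC(=O)c1c(F)cc(F)cc1O2
F6 | step 2 | (E)-5,7-difluoro-2',6'-dimethoxy-3-(4-methoxybenzylidene)spiro[chromane-2,1'-cyclohexa-2',5'-diene]-4,4'-dione | COC1=CC(=O)C=C(OC)C12Oc1cc(F)cc(F)c1C(=O)/C2=C/c1ccc(OC)cc1
F7 | step 3 | 2',5,6',7-tetramethoxy-4-(trimethylsilyloxy)spiro[chromene-2,1'-cyclohexa-2',5'-dien]-4'-one | COC1=CC(=O)C=C(OC)C12C=C(O[Si](C)(C)C)c1c(OC)cc(OC)cc1O2
F8 | step 3 | 2',5,6',7-tetramethoxy-3-[methoxy(4-methoxyphenyl)methyl]spiro[chromane-2,1'-cyclohexa-2',5'-diene]-4,4'-dione (diastereomer mixture) | COC1=CC(=O)C=C(OC)C12Oc1cc(OC)cc(OC)c1C(=O)C2C(OC)c1ccc(OC)cc1
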